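**Plan**

- Target: 5,7-dihydroxy-2-(4-hydroxy-2-methoxyphenyl)-3-prenyl-4H-chromen-4-one (rings A, B, C; achiral).
- Feature used: ring C contains the aryl ether bond O1–C8a, and C8a of ring A is ortho to the C4 carbonyl and meta to both ring A oxygens (at C5 and C7). A bromide at C8a of an open-chain 2-prenyl-1,3-diketone can therefore be displaced by the ring B ketone oxygen, which becomes O1.
- Retrosynthetic cuts, in order: three phenolic allyl ethers; O1–C8a (intramolecular enolate O-arylation); C3–C4 (aldol, then oxidation); C3–CH2 of the prenyl group (enolate alkylation); C4–C4a (formylation next to bromine).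
- Forward: rings A and B are bought as arenes and elaborated separately (ring A aldehyde 5, ring B prenyl ketone 10), joined at C3–C4, oxidised to diketone 14, and ring C, the only ring formed, is closed last at O1–C8a.
- Stereochemistry: none in the target; the sp3 centres of 13 and 14 are transient and are erased by oxidation and by ring closure.

Key step: step 7

Assumption: compounds 1, 2, 6 and 8 are taken as purchasable, and the target has no stereocentre and no stereogenic alkene, so no stereocontrol is planned.

**Step 1**
Reactants: 1 5-bromobenzene-1,3-diol; 2 allyl bromide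
Product: 3 1-bromo-3,5-bis(allyloxy)benzene
Conditions: allyl bromide (2.5 equiv), K2CO3 (3 equiv), DMF, rt to 50 °C
Reagents that add atoms: allyl bromide (compound 2), C=CCBr
Why: Williamson ether synthesis, in which both phenols are O-alkylated by the primary allylic bromide under K2CO3 in a polar aprotic solvent while the aryl bromide is inert.

**Step 2**
Reactants: 3 1-bromo-3,5-bis(allyloxy)benzene
Product: 5 2-bromo-4,6-bis(allyloxy)benzaldehyde, via iminium salt 4 (not isolated)
Conditions: POCl3 (1.5 equiv), DMF, 0 °C then 80 °C; aq. NaOAc, rt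
Reagents that add atoms: N,N-dimethylformamide, CN(C)C=O; water, O
Why: Vilsmeier–Haack formylation, in which the chloroiminium electrophile should attack the ring carbon next to bromine (para to one allyloxy group, ortho to the other) rather than the more crowded carbon between the two ethers, as is known for the corresponding dimethyl ether, and aqueous NaOAc then hydrolyses iminium salt 4 to the aldehyde.

**Step 3**
Reactants: 6 1-(4-hydroxy-2-methoxyphenyl)ethanone; 2 allyl bromide
Product: 7 1-[4-(allyloxy)-2-methoxyphenyl]ethanone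
Conditions: allyl bromide (1.2 equiv), K2CO3 (1.5 equiv), acetone, reflux
Reagents that add atoms: allyl bromide (compound 2), C=CCBr
Why: Williamson ether synthesis on the only free phenol, under a base too weak to enolise the aryl methyl ketone appreciably, so O-allylation is expected exclusively.

**Step 4**
Reactants: 7 1-[4-(allyloxy)-2-methoxyphenyl]ethanone; 8 prenyl bromide
Product: 10 1-[4-(allyloxy)-2-methoxyphenyl]-5-methylhex-4-en-1-one, via lithium enolate 9 (not isolated)
Conditions: LDA (lithium diisopropylamide, LiN(iPr)2, 1.05 equiv), THF, −78 °C; prenyl bromide (1.0 equiv), −78 to 0 °C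
Reagents that add atoms: prenyl bromide (compound 8), CC(C)=CCBr
Why: Kinetic lithium enolate alkylation, in which LDA deprotonates the methyl ketone completely at low temperature and enolate 9 displaces bromide from the unhindered CH2 end of the allylic halide, with one equivalent of base and electrophile limiting double alkylation.

**Step 5**
Reactants: 10 1-[4-(allyloxy)-2-methoxyphenyl]-5-methylhex-4-en-1-one; 5 2-bromo-4,6-bis(allyloxy)benzaldehyde
Product: 13 3-[2-bromo-4,6-bis(allyloxy)phenyl]-3-hydroxy-1-[4-(allyloxy)-2-methoxyphenyl]-2-(3-methylbut-2-en-1-yl)propan-1-one (racemic mixture of diastereomers), via lithium enolate 11 (not isolated), via lithium aldolate 12 (not isolated)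
Conditions: LDA (1.1 equiv), THF, −78 °C; then 5 in THF, −78 °C; AcOH quench at −78 °C
Reagents that add atoms: none
Why: Directed (crossed) lithium aldol addition of preformed enolate 11 to the non-enolisable aldehyde 5, with a cold AcOH quench of aldolate 12 to suppress retro-aldol, and with both new stereocentres left uncontrolled because the carbinol is oxidised in step 6 and the α-centre becomes sp2 in step 7.

**Step 6**
Reactants: 13 the aldol from step 5
Product: 14 1-[2-bromo-4,6-bis(allyloxy)phenyl]-3-[4-(allyloxy)-2-methoxyphenyl]-2-(3-methylbut-2-en-1-yl)propane-1,3-dione (racemic at the enolisable central carbon)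
Conditions: Dess–Martin periodinane (1.5 equiv), CH2Cl2, 0 °C to rt
Reagents that add atoms: none
Why: Dess–Martin oxidation of a hindered secondary benzylic alcohol to the ketone under near-neutral conditions that should leave the prenyl and allyl alkenes and the aryl bromide untouched, while the alkyl group on the central carbon prevents over-oxidation to a vicinal tricarbonyl.

**Step 7**
Reactants: 14 the 2-prenyl-1,3-diketone from step 6
Product: 16 5,7-bis(allyloxy)-2-[4-(allyloxy)-2-methoxyphenyl]-3-(3-methylbut-2-en-1-yl)-4H-chromen-4-one, via cesium enolate 15 (not isolated)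
Conditions: CuI (10 mol %), 1,10-phenanthroline (20 mol %), Cs2CO3 (2 equiv), dry degassed DMF, 90 °C, argon
Reagents that add atoms: none
Why: Cs2CO3 converts the diketone into the chelated cesium enolate 15; the CuI/phenanthroline catalyst (monovalent copper) binds the enolate oxygen of the ring B carbonyl, inserts into the C8a–Br bond of ring A, and C–O reductive elimination from the aryl copper intermediate (trivalent copper) forms O1–C8a. The closest known reaction type is the Ullmann-type intramolecular O-arylation of 1-(2-haloaryl)-1,3-diketones to chromones and flavones, which also tolerates a substituent on the central carbon. Ring C closes as a six-membered ring by ipso substitution at the sp2 carbon C8a, with bromide leaving from outside the new ring and a seven-membered copper chelate as the preceding intermediate. No stereocentre is created, and the racemic sp3 centre of 14 becomes the sp2 carbon C3 that carries the prenyl group. The step needs O-arylation by the distal (ring B) enolate oxygen: C-arylation or attack by the ring A carbonyl oxygen would require a four-membered ring, the ketone ortho to bromine activates C8a, and the two allyloxy groups are meta to it and do not retard substitution. Dry, degassed conditions are chosen so that retro-Claisen cleavage of the diketone and reductive loss of bromine should not compete.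

**Step 8**
Reactants: 16 the tri-O-allyl flavone from step 7
Product: 17 5,7-dihydroxy-2-(4-hydroxy-2-methoxyphenyl)-3-(3-methylbut-2-en-1-yl)-4H-chromen-4-one (target)
Conditions: Pd(PPh3)4 (10 mol %), morpholine (10 equiv), THF, rt; dilute aqueous citric acid work-up
Reagents that add atoms: none
Why: Tsuji–Trost-type deallylation, in which zerovalent palladium from Pd(PPh3)4 ionises each aryl allyl ether to a phenoxide and an allyl fragment that morpholine captures irreversibly, while the C-bound prenyl group has no leaving group and the methyl ether is inert.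

**Compound list**

1 | 5-bromobenzene-1,3-diol | Oc1cc(O)cc(Br)c1 | starting material
2 | allyl bromide (3-bromoprop-1-ene) | C=CCBr | starting material
3 | 1-bromo-3,5-bis(allyloxy)benzene | C=CCOc1cc(Br)cc(OCC=C)c1 | intermediate
4 | N-{[2-bromo-4,6-bis(allyloxy)phenyl]methylidene}-N-methylmethanaminium dichlorophosphate (aryl iminium salt) | C=CCOc1cc(Br)c(C=[N+](C)C)c(OCC=C)c1.[O-]P(=O)(Cl)Cl | intermediate (not isolated)
5 | 2-bromo-4,6-bis(allyloxy)benzaldehyde | C=CCOc1cc(Br)c(C=O)c(OCC=C)c1 | intermediate
6 | 1-(4-hydroxy-2-methoxyphenyl)ethanone | CC(=O)c1ccc(O)cc1OC | starting material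
7 | 1-[4-(allyloxy)-2-methoxyphenyl]ethanone | CC(=O)c1ccc(OCC=C)cc1OC | intermediate
8 | prenyl bromide (1-bromo-3-methylbut-2-ene) | CC(C)=CCBr | starting material
9 | lithium 1-[4-(allyloxy)-2-methoxyphenyl]ethen-1-olate (lithium enolate of 7) | [Li+].[O-]C(=C)c1ccc(OCC=C)cc1OC | intermediate (not isolated)
10 | 1-[4-(allyloxy)-2-methoxyphenyl]-5-methylhex-4-en-1-one | CC(C)=CCCC(=O)c1ccc(OCC=C)cc1OC | intermediate
11 | lithium (Z)-1-[4-(allyloxy)-2-methoxyphenyl]-5-methylhexa-1,4-dien-1-olate (lithium enolate of 10; geometry immaterial) | [Li+].CC(C)=CC/C=C(\[O-])c1ccc(OCC=C)cc1OC | intermediate (not isolated)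
12 | lithium 1-[2-bromo-4,6-bis(allyloxy)phenyl]-3-[4-(allyloxy)-2-methoxyphenyl]-2-(3-methylbut-2-en-1-yl)-3-oxopropan-1-olate (lithium aldolate, mixture of diastereomers) | [Li+].C=CCOc1cc(Br)c(C([O-])C(CC=C(C)C)C(=O)c2ccc(OCC=C)cc2OC)c(OCC=C)c1 | intermediate (not isolated)
13 | 3-[2-bromo-4,6-bis(allyloxy)phenyl]-3-hydroxy-1-[4-(allyloxy)-2-methoxyphenyl]-2-(3-methylbut-2-en-1-yl)propan-1-one (racemic mixture of diastereomers) | C=CCOc1cc(Br)c(C(O)C(CC=C(C)C)C(=O)c2ccc(OCC=C)cc2OC)c(OCC=C)c1 | intermediate
14 | 1-[2-bromo-4,6-bis(allyloxy)phenyl]-3-[4-(allyloxy)-2-methoxyphenyl]-2-(3-methylbut-2-en-1-yl)propane-1,3-dione (racemic) | C=CCOc1cc(Br)c(C(=O)C(CC=C(C)C)C(=O)c2ccc(OCC=C)cc2OC)c(OCC=C)c1 | intermediate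
15 | cesium enolate of 14 (drawn as the ring B enolate; delocalised) | [Cs+].C=CCOc1cc(Br)c(C(=O)C(CC=C(C)C)=C([O-])c2ccc(OCC=C)cc2OC)c(OCC=C)c1 | intermediate (not isolated)
16 | 5,7-bis(allyloxy)-2-[4-(allyloxy)-2-methoxyphenyl]-3-(3-methylbut-2-en-1-yl)-4H-chromen-4-one | C=CCOc1ccc(-c2oc3cc(OCC=C)cc(OCC=C)c3c(=O)c2CC=C(C)C)c(OC)c1 | intermediate
17 | 5,7-dihydroxy-2-(4-hydroxy-2-methoxyphenyl)-3-(3-methylbut-2-en-1-yl)-4H-chromen-4-one | COc1cc(O)ccc1-c1oc2cc(O)cc(O)c2c(=O)c1CC=C(C)C | target

**Totals**

Total step count: 8. Longest linear sequence: 6 steps (steps 3, 4, 5, 6, 7, 8 from compound 6; equally steps 1, 2, 5, 6, 7, 8 from compound 1).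

**Steps most likely to fail, with fallbacks**

Step 5. The α-branched enolate 11 may add only slowly to the electron-rich aldehyde 5, which carries two ortho substituents, and the crowded aldolate may revert by retro-aldol on warming, so that conversion stalls. The fallback sets out from 7 and 5 and postpones the prenylation. The unbranched enolate 9 (LDA, THF, −78 °C) is added to 5 and quenched cold with AcOH to give 3-[2-bromo-4,6-bis(allyloxy)phenyl]-3-hydroxy-1-[4-(allyloxy)-2-methoxyphenyl]propan-1-one F1. Oxidation with Dess–Martin periodinane (1.1 equiv, CH2Cl2) gives 1-[2-bromo-4,6-bis(allyloxy)phenyl]-3-[4-(allyloxy)-2-methoxyphenyl]propane-1,3-dione F2. C-alkylation of F2 at the central carbon with prenyl bromide 8 (K2CO3, acetone, reflux) returns to the route at 14; step 4 is then not needed.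

Step 7. The congested diketone enolate may fragment by retro-Claisen cleavage (adventitious water, or dimethylamine from DMF), bromine may be lost reductively, or insertion of copper into the C–Br bond may be too slow. The fallback closes ring C at O1–C2 by cyclodehydration instead; it sets out from 10 and 2. Purchased 2,4,6-trihydroxybenzaldehyde F3 is tri-O-allylated with 2 (K2CO3, DMF) to 2,4,6-tris(allyloxy)benzaldehyde F4. Aldol addition of enolate 11 (from 10 and LDA) to F4 gives 1-[4-(allyloxy)-2-methoxyphenyl]-3-hydroxy-2-(3-methylbut-2-en-1-yl)-3-[2,4,6-tris(allyloxy)phenyl]propan-1-one F5. Dess–Martin oxidation gives 1-[4-(allyloxy)-2-methoxyphenyl]-2-(3-methylbut-2-en-1-yl)-3-[2,4,6-tris(allyloxy)phenyl]propane-1,3-dione F6. Pd(PPh3)4 with morpholine in THF removes all four allyl groups to give 1-(4-hydroxy-2-methoxyphenyl)-2-(3-methylbut-2-en-1-yl)-3-(2,4,6-trihydroxyphenyl)propane-1,3-dione F7. Either of the two equivalent ortho phenols of ring A in F7 adds to the ring B ketone, and catalytic p-toluenesulfonic acid in MeOH at 40 °C dehydrates the hemiketal. The fallback comes back to the route at the target 17.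

Step 4. Proton exchange between the product ketone and unreacted enolate 9 may lead to double prenylation alongside recovered 7. The fallback sets out from 7 and uses a β-keto ester to enforce monoalkylation. Claisen condensation of 7 with diethyl carbonate (NaH, THF, reflux) gives ethyl 3-[4-(allyloxy)-2-methoxyphenyl]-3-oxopropanoate F8. Alkylation with prenyl bromide 8 (K2CO3, acetone, reflux) gives ethyl 2-[4-(allyloxy)-2-methoxybenzoyl]-5-methylhex-4-enoate F9. Hydrolysis and decarboxylation in one operation (NaOH, aqueous EtOH, reflux; then acidification) returns to the route at 10.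

**Further compounds**

F1 | step 5 | 3-[2-bromo-4,6-bis(allyloxy)phenyl]-3-hydroxy-1-[4-(allyloxy)-2-methoxyphenyl]propan-1-one (racemic) | C=CCOc1cc(Br)c(C(O)CC(=O)c2ccc(OCC=C)cc2OC)c(OCC=C)c1
F2 | step 5 | 1-[2-bromo-4,6-bis(allyloxy)phenyl]-3-[4-(allyloxy)-2-methoxyphenyl]propane-1,3-dione | C=CCOc1cc(Br)c(C(=O)CC(=O)c2ccc(OCC=C)cc2OC)c(OCC=C)c1
F3 | step 7 | 2,4,6-trihydroxybenzaldehyde (purchased) | O=Cc1c(O)cc(O)cc1O
F4 | step 7 | 2,4,6-tris(allyloxy)benzaldehyde | C=CCOc1cc(OCC=C)c(C=O)c(OCC=C)c1
F5 | step 7 | 1-[4-(allyloxy)-2-methoxyphenyl]-3-hydroxy-2-(3-methylbut-2-en-1-yl)-3-[2,4,6-tris(allyloxy)phenyl]propan-1-one (racemic mixture of diastereomers) | C=CCOc1cc(OCC=C)c(C(O)C(CC=C(C)C)C(=O)c2ccc(OCC=C)cc2OC)c(OCC=C)c1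
F6 | step 7 | 1-[4-(allyloxy)-2-methoxyphenyl]-2-(3-methylbut-2-en-1-yl)-3-[2,4,6-tris(allyloxy)phenyl]propane-1,3-dione (racemic) | C=CCOc1cc(OCC=C)c(C(=O)C(CC=C(C)C)C(=O)c2ccc(OCC=C)cc2OC)c(OCC=C)c1
F7 | step 7 | 1-(4-hydroxy-2-methoxyphenyl)-2-(3-methylbut-2-en-1-yl)-3-(2,4,6-trihydroxyphenyl)propane-1,3-dione (racemic) | COc1cc(O)ccc1C(=O)C(CC=C(C)C)C(=O)c1c(O)cc(O)cc1O
F8 | step 4 | ethyl 3-[4-(allyloxy)-2-methoxyphenyl]-3-oxopropanoate | CCOC(=O)CC(=O)c1ccc(OCC=C)cc1OC
F9 | step 4 | ethyl 2-[4-(allyloxy)-2-methoxybenzoyl]-5-methylhex-4-enoate (racemic) | CCOC(=O)C(CC=C(C)C)C(=O)c1ccc(OCC=C)cc1OC
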